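**Assumption:** the target SMILES contains no stereocentres, so the target is achiral and no enantiocontrol is needed. It is 5,7-dihydroxy-6,3′,4′,5′-tetramethoxyisoflavone (C19H18O8).

## Retrosynthetic overview
- The C5-OH and C7-OH come from the 5,6,7-trimethoxy precursor by two different demethylations. A nucleophilic thiolate cleaves the C7 methyl ether first, and a chelation-assisted BCl3 cleavage removes the C5 methyl ether.
- The pyranone (C) ring comes from C2 formylation of an ortho-hydroxy deoxybenzoin followed by cyclodehydration, using DMF as the C2 source.
- The deoxybenzoin comes from BF3-mediated C-acylation of 3,4,5-trimethoxyphenol with 3,4,5-trimethoxyphenylacetic acid. The two ortho positions of the phenol are equivalent, so one regioisomer forms and the 5,6,7-oxygenation pattern is fixed.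
- Ring order: the A and B arenes are already present, the A-ring–C4 carbonyl bond is made first, and the C ring closes second.

## Forward route

**Step 1**
Reactants: 1 (3,4,5-trimethoxyphenol) and 2 (3,4,5-trimethoxyphenylacetic acid)
Product: 3, 1-(2-hydroxy-4,5,6-trimethoxyphenyl)-2-(3,4,5-trimethoxyphenyl)ethan-1-one
Conditions: BF3·OEt2 (neat or minimal solvent), 80–90 °C, then aqueous NaOAc work-up
Reagents that add atoms: none (BF3·OEt2 is an activator and leaves no atoms in the product)
Why: BF3 converts the arylacetic acid into an acyl-BF2 species that acylates the electron-rich phenol at carbon (Friedel–Crafts / Hoesch-type acylation). Both ortho positions are equivalent, so there is one regioisomer, and the OH···O=C chelate stabilises the product. No stereocentre is formed.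

**Step 2**
Reactants: 3 (the deoxybenzoin) and 4 (DMF)
Product: 5, 5,6,7,3′,4′,5′-hexamethoxyisoflavone
Conditions: BF3·OEt2, DMF, 50–60 °C; then MeSO2Cl, 60–80 °C; H2O work-up
Reagents that add atoms: DMF, CN(C)C=O (supplies C2 of the chromone; MeSO2Cl, CS(=O)(=O)Cl, only activates and leaves no atoms in the product)
Why: BF3/DMF, activated by MeSO2Cl, formylates the benzylic CH2 in a Vilsmeier-type step to give an enaminone/enol-aldehyde. The only free phenol then closes onto the formyl carbon and eliminates to form the C2=C3 bond of the isoflavone (Wähälä-type one-pot isoflavone synthesis). Nothing is stereogenic.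

**Step 3**
Reactants: 5
Product: 6, 7-hydroxy-5,6,3′,4′,5′-pentamethoxyisoflavone
Conditions: NaSEt (1.5–2 equiv), DMF, 60–90 °C; dilute HCl work-up
Reagents that add atoms: none (the thiolate removes the methyl group as EtSMe; HCl only protonates the phenoxide)
Why: SN2 O-demethylation by thiolate. The 7-OMe is para to the C4a-bound carbonyl, so its phenoxide is a vinylogous carboxylate and the best leaving group. The 5-OMe is hindered by the peri carbonyl and the 6-OMe. The 6-OMe and the B-ring methoxyls are not conjugated to the carbonyl and react much more slowly.

**Step 4**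
Reactants: 6
Product: 7, target
Conditions: BCl3 (2.5–3 equiv), CH2Cl2, −78 °C to 0 °C; aqueous NaHCO3 quench
Reagents that add atoms: none (BCl3 leaves as boron salts and MeCl)
Why: BCl3 binds the C4 carbonyl and the peri 5-OMe as a six-membered chelate and delivers chloride to the methyl group, giving selective peri O-demethylation at C5 (chelation-controlled Lewis-acid cleavage). The 7-OH only consumes one equivalent of BCl3 as the borate. The non-chelated 6-OMe and the B-ring OMe groups survive at low temperature.

## Compound list
1 | 3,4,5-trimethoxyphenol | COc1cc(O)cc(OC)c1OC | starting material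
2 | 3,4,5-trimethoxyphenylacetic acid | COc1cc(CC(=O)O)cc(OC)c1OC | starting material
3 | 1-(2-hydroxy-4,5,6-trimethoxyphenyl)-2-(3,4,5-trimethoxyphenyl)ethanone | COc1cc(CC(=O)c2c(O)cc(OC)c(OC)c2OC)cc(OC)c1OC | intermediate
4 | N,N-dimethylformamide | CN(C)C=O | starting material
5 | 5,6,7,3′,4′,5′-hexamethoxyisoflavone | COc1cc(-c2coc3cc(OC)c(OC)c(OC)c3c2=O)cc(OC)c1OC | intermediate
6 | 7-hydroxy-5,6,3′,4′,5′-pentamethoxyisoflavone | COc1cc(-c2coc3cc(O)c(OC)c(OC)c3c2=O)cc(OC)c1OC | intermediate
7 | 5,7-dihydroxy-6,3′,4′,5′-tetramethoxyisoflavone | COc1cc(-c2coc3cc(O)c(OC)c(O)c3c2=O)cc(OC)c1OC | target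

**Total steps:** 4. **Longest linear sequence:** 4 steps (1 → 3 → 5 → 6 → 7).

## Three steps most likely to fail
1. **Step 4 (BCl3 demethylation).** The 6-OMe, or the 4′-OMe flanked by two OMe groups, may also be cleaved.
   *Fallback (different approach):* do the A-ring demethylations before the B ring is attached. Make 3-iodo-5,6,7-trimethoxychromone from 2-hydroxy-4,5,6-trimethoxyacetophenone via the DMF-DMA enaminone and I2. Demethylate it, then attach the B ring by Suzuki coupling with 3,4,5-trimethoxyphenylboronic acid (Pd(PPh3)4, Na2CO3).
2. **Step 3 (thiolate 7-demethylation).** Selectivity may be poor, with attack at the 5-OMe or 6-OMe, or thiolate may add to C2.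
   *Fallback (different approach):* use a differentiated A ring from the start. Build a 2-hydroxy-4,6-bis(benzyloxy)-5-methoxyphenyl deoxybenzoin, cyclise it as in step 2, and remove the benzyl groups with BCl3 and pentamethylbenzene as cation scavenger at −78 °C. Avoid Pd/H2, which would reduce C2=C3. No methyl ether then needs to be discriminated.
3. **Step 1 (BF3 Friedel–Crafts acylation).** The yield may be low because of partial demethylation or self-acylation of the arylacetic acid.
   *Fallback (different approach):* MOM-directed ortho-lithiation of MOM-protected 3,4,5-trimethoxyphenol, addition to the Weinreb amide of 3,4,5-trimethoxyphenylacetic acid, and acidic MOM removal to give 3.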